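(The numbers in the tables come from a simulation for substances that don't exist, and the scatter is random.)

Take the alder run, where 60.6% of the starting material stood at 4.00 min, and the cedar run, where 41.2% stood at 0.667 min. Turn each first reading into a pseudo-first-order time τ, the time for starting material to fall by a factor e with partner held at its charge: 7.99 min for alder and 0.752 min for cedar.

| flask | starting material | partner | temperature | remark | time |
|---|---|---|---|---|---|
| birch | 0.50 M | 1 equiv | 65 °C | run made earlier |  |
| cedar | 0.50 M | 2.2 equiv | 100 °C | run made earlier |  |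
| alder | 1 M | 1.5 equiv | 65 °C | run made earlier |  |
| theta | 0.50 M | 1.50 equiv | 130 °C |  | 2.5 min |
| delta | 0.50 M | 1.50 equiv | 70 °C |  | 2.5 min |
| epsilon | 0.50 M | 1.50 equiv | 90 °C |  | 2.5 min |
| alpha | 0.50 M | 1.50 equiv | 110 °C |  | 2.5 min |

| run | time / min | single product / % | starting material / % |
|---|---|---|---|
| birch | 8.00 | 11.9 | 72.1 |
| birch | 15.0 | 15.8 | 58.6 |
| birch | 25.0 | 18.8 | 47.7 |
| birch | 30.0 | 18.6 | 43.0 |
| birch | 40.0 | 18.8 | 38.5 |
| birch | 50.0 | 19.7 | 35.0 |
| cedar | 0.667 | 21.3 | 41.2 |
| cedar | 1.00 | 20.8 | 28.9 |
| cedar | 2.00 | 13.5 | 13.6 |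
| cedar | 3.00 | 8.9 | 7.7 |
| cedar | 6.00 | 2.8 | 1.9 |
| cedar | 8.00 | 0.9 | 1.0 |
| alder | 4.00 | 15.6 | 60.6 |
| alder | 8.00 | 19.2 | 42.8 |
| alder | 12.0 | 19.5 | 32.5 |
| alder | 25.0 | 18.4 | 18.7 |
| alder | 50.0 | 15.5 | 11.9 |

(readings scatter by 0.5 percentage points)

- the numbers in the tables scatter with a standard deviation of 0.5 percentage points

1. the flask with the highest amount of single product, in percent of the starting material charged ("all alike" if they lie within 1.5 percentage points) (theta / delta / epsilon / alpha / all alike)
2. final single product, as a percentage of the starting material charged, in theta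
3. final single product, as a percentage of the starting material charged, in delta
4. final single product, as a percentage of the starting material charged, in epsilon
5. final single product, as a percentage of the starting material charged, in alpha

Assume the loss of starting material is first order in partner, so that τ scales inversely with partner molarity; at the 0.750 M of partner in the new flasks, τ becomes 16.0 min at 65 °C and 1.10 min at 100 °C. Draw ln τ straight against temperature, extending the line for the hotter flasks, and divide 2.5 min by τ: epsilon gets 1.06, and this ratio is the exposure Θ, the flask's time counted in units of τ. Delta gets 0.229, alpha 4.86 and theta 22.4.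

Now read the outcome off Θ: the highest cedar reading of single product stands at Θ = 0.887, the highest alder reading at 1.50, and the Θ of epsilon lies between these two, with delta below them and alpha above them, so expect epsilon on top, with 34.8% of its starting material left. Then test the single number: cedar at Θ = 7.98 held 2.8% of single product, but alder at 6.26 held more, 15.5%, so use Θ to place a flask against the highest readings and not to give amounts on the late side.

The forecast named epsilon as the highest flask, with 10.5% of single product in delta, 20% in epsilon, 11.5% in alpha and 7% in theta, from its view that “The runs fit parallel and consecutive steps”.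

The flasks gave 10.5% of single product in delta, 20.6% in epsilon, which is more than in any of the others, 12.5% in alpha and 4.61% in theta.

    starting material + partner → single product (k = 0.00180 M⁻¹ s⁻¹, Ea = 82.0 kJ mol⁻¹)
    starting material + partner → other mono adduct (k = 6.90 × 10⁻⁴ M⁻¹ s⁻¹, Ea = 82.0 kJ mol⁻¹)
    partner + single product → bis adduct (k = 0.00300 M⁻¹ s⁻¹, Ea = 88.0 kJ mol⁻¹)
    partner + other mono adduct → bis adduct (k = 8.00 × 10⁻⁴ M⁻¹ s⁻¹, Ea = 64.0 kJ mol⁻¹)
    starting material → decomposition product (k = 1.60 × 10⁻⁵ s⁻¹, Ea = 118 kJ mol⁻¹)
    single product ⇌ isomer of the product (K = 0.410, k = 0.0380 s⁻¹, Ea = 94.0 kJ mol⁻¹, ΔH = −37.0 kJ mol⁻¹)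
    (constants at 70 °C)

Epsilon held 38.6% of its starting material at 2.50 min against the 34.8% from Θ. At 0.747 min in epsilon, single product was made twice as fast as it was used up, each step taken net, with a half-life of 1.2 min by the step to bis adduct; at 2.50 min in epsilon that half-life was 2.0 min, with 46.3% of the partner's charge present.

Read epsilon at 6.0 min instead: Θ grows to 2.53, and alder, with the same equivalents, held 19.5% and 18.4% of single product at Θ = 1.50 and 3.13, so expect a little less than the 20.6% of epsilon at 2.5 min. That flask gives 17.6% of single product.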